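## Analysis of the target

Epimedokoreanin B is luteolin (5,7,3',4'-tetrahydroxyflavone) carrying two prenyl (3-methylbut-2-enyl) groups, one on C8 of ring A and one on C5' of ring B. The core is a 2-arylchromen-4-one: benzo ring A fused to the pyranone ring C (O1, C2=C3, C4=O), with the catechol ring B on C2. There is no stereocentre, and both side-chain alkenes end in a C(CH3)2 carbon, so no alkene geometry has to be set. Of the four phenols, 5-OH is tied to the C4 carbonyl by a hydrogen bond and is the least reactive, 7-OH is the most acidic, and 3'-OH/4'-OH form an oxidation-prone catechol in which 4'-OH is the more acidic because it is conjugated through C2=C3 with C4=O. Each prenyl group lies ortho to a free phenol (C8 beside 7-OH, C5' beside 4'-OH); under acid such a pair closes to a 2,2-dimethylchroman and the trisubstituted alkene adds water or alcohols. The difficulty is therefore one of position and timing: the carbon substituents must go to C8 and not C6, and to C5' and not C2' or C6', and the fragile C5 units must survive the chemistry that places them. The strategy rests on the constitution of the side chains, Ar–CH2–CH=C(CH3)2: the Ar–CH2 bond stands ortho to an oxygen and can come from an oxygen-to-carbon allyl shift, while the terminal CH=C(CH3)2 bond can be kept as CH=CH2 and completed last by metathesis.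

## Retrosynthetic reasoning

**Target 14 back to 13.** Only O–C bonds are cut: the three methoxymethyl (MOM) acetals on O7, O3' and O4'. The tetraphenol itself is poorly soluble in the medium of the preceding step and its catechol could bind the catalyst, so these three oxygens are masked until the end. The chelated 5-OH needs no mask. The forward step must cleave three acetals under acid mild enough to leave the two prenyl alkenes and their neighbouring phenols alone.

**13 back to 9 and 10.** The two trisubstituted C=C bonds of the side chains are cut, which turns each prenyl group into a plain allyl group. This is the best place to cut because it removes the acid- and heat-sensitive prenyl motif from every earlier step and raises no stereochemical question. The forward reaction is a double cross-metathesis in which each terminal CH=CH2 of 9 takes over the isopropylidene end of 10.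

**9 back to 7 and 8.** Three O–CH2 bonds are cut. The forward step alkylates 7-OH, 3'-OH and 4'-OH of 7 with 8 and leaves the hydrogen-bonded 5-OH free.

**7 back to 4.** The aryl–CH2 bonds at C8 and C5' are cut and each allyl group is returned to the neighbouring oxygen (O7 and O4'). These C–C bonds are ortho to oxygen and are exactly those a Claisen rearrangement forms, so the ring positions of the side chains are decided by which oxygens carry the allyl groups. On ring B only C5' is open ortho to O4'. On ring A the forward step has to favour C8 over C6.

**4 back to 1 and 2.** Two O–allyl bonds are cut. The forward step relies on the acidity order of 1 (7-OH > 4'-OH > 3'-OH >> 5-OH) to put exactly two allyl groups from 2 on O7 and O4'. The entire carbon skeleton of rings A, B and C is bought with 1.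

## Alternatives that were turned down

**Alternative 1:** The disconnection is at C4–C4a of ring C. The open precursor is the (Z)-3-aryl-3-aryloxyacrylic acid A2, which already holds the O1–C2 bond and both prenyl groups. Activation of the acid and intramolecular Friedel–Crafts acylation of ring A, at the one free carbon ortho to the ether oxygen, would give 3',4'-di-O-allyl-5-O-methyl epimedokoreanin B A1.
- For it: the route is convergent, and on ring-A regiochemistry it is stronger than the chosen route, because C8 versus C6 is settled by the substitution pattern of the aryloxy part before ring C exists.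
- Against it: generating the acylating species needs strong Brønsted or Lewis acid, and A2 carries two trisubstituted alkenes, one of them ortho to the free 7-OH. These are better proton acceptors and π-nucleophiles than the arene carbon that has to react, so chroman closure, cation–olefin reactions and acylation of an alkene are the expected competitors.
- The Z geometry of A2 must also be secured, since the other isomer cannot reach ring A.
- After the key step three more groups have to leave: two O-allyl ethers and the 5-O-methyl group, the last again calling for a Lewis acid next to prenyl groups.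
- Both aryl halves must be prenylated and joined from small arenes first, so the step count lies well above five.
- Comparison: the chosen route gives up the built-in regiocontrol but starts from the finished skeleton 1 and keeps every strongly acidic or hot step away from a prenyl group.

**Alternative 2:** The disconnection is at C4a–C5, so ring A is built last on a pyranone that becomes ring C. The precursor A4 (drawn as the methyl ester) is a 2-aryl-4-pyranone bearing a CH(prenyl)–CO–CH2–CO2CH3 chain at C6. Its vinylogous enolate would attack the ester through pyranone C5 (Claisen condensation), and enolisation would give ring A as the free 5,7-diol, 3',4'-di-O-MOM epimedokoreanin B A3.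
- For it: the closure mirrors the polyketide origin of ring A; the C8 prenyl group is fixed by construction (stronger than the chosen route on this point); and ring A needs no protecting groups.
- Against it: the first proton lost from A4 is that of the CH2 between ketone and ester, and the resulting enolate makes the ester a poor electrophile. Ring closure then needs a dianion reacting through its least nucleophilic terminus, the α-carbon of a vinylogous ester.
- O-acylation, aldol closures and base-induced opening of the pyranone compete.
- Making A4 requires site-selective C-prenylation among several acidic positions and a long series of C–C bond formations.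
- Comparison: the key step has no close precedent on such a substrate, whereas the chosen route uses only standard reaction types and is five steps from 1.

**Alternative 3:** The same two aryl–CH2 bonds are cut as in the chosen Claisen step, but with complete C5 units. The precursor is 5-O-prenyl-4'-O-(1,1-dimethylallyl)-7,3'-di-O-MOM-luteolin A6. On heating, the ring-A unit would travel by a [3,3] shift from O5 to C6 and by a second [3,3] shift on to C8. The ring-B unit would move in one [3,3] shift from O4' to C5', which turns the reversed ether into a normal prenyl group. The product is 7,3'-di-O-MOM epimedokoreanin B A5.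
- For it: it is atom-economical, needs no metal catalyst and no separate step to complete the side chains. The C8 selectivity of the two-shift pathway is arguably more secure than the C8/C6 choice in step 2 of the chosen route, so it is stronger on that point.
- Against it: A6 demands alkylation of the chelated 5-OH and a tertiary allylic ether on O4' while O7 and O3' carry MOM groups. That is the reverse of the natural reactivity order of 1, so the flavone would have to be assembled from differentiated building blocks or taken through several extra protection steps. The tertiary aryl ether cannot be made by simple alkylation.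
- The rearrangement exposes finished prenyl groups, each next to a newly freed phenol, to the highest temperature of the route. The ring-A unit may stop at C6 in reversed form, and ortho-prenyl phenols can close to chromans under heat.
- It ends with the same acidic MOM cleavage as the chosen route.
- Comparison: the chosen route pays with one extra bond-forming operation, but it uses the acidity order of 1 as it is, runs the hot step on robust allyl groups, and forms the prenyl alkenes at 40 °C.

Key step: step 4

Remark: in steps 3 and 5 three MOM groups are put on or taken off in one operation; the partly protected flavones on the way (several, in no fixed order) are stages of one reaction and carry no numbers, whereas the one or two defined half-converted compounds of steps 1, 2 and 4 are numbered.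

## Route

Step 1
Reactants: 1 luteolin; 2 allyl bromide
Product: 4 7,4'-di-O-allylluteolin [7-allyloxy-2-(4-allyloxy-3-hydroxyphenyl)-5-hydroxychromen-4-one], via 7-O-allylluteolin 3 (not isolated)
Conditions: allyl bromide (2.1 equiv), K2CO3 (2.2 equiv), DMF, 0 °C → rt, Ar
Reagents that add atoms: allyl bromide, C=CCBr
Why: Williamson ether synthesis under stoichiometric control: with the acidity order 7-OH > 4'-OH > 3'-OH >> 5-OH (the 4'-phenoxide is conjugated through C2=C3 with C4=O, 5-OH is locked in the chelate), two equivalents of base and halide should alkylate O7 first and O4' second. The 3'-OH and 5-OH should stay free.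

Step 2
Reactants: 4 7,4'-di-O-allylluteolin
Product: 7 8,5'-diallylluteolin [8-allyl-2-(3-allyl-4,5-dihydroxyphenyl)-5,7-dihydroxychromen-4-one], via 8-allyl-4'-O-allylluteolin 5 (not isolated), via 5'-allyl-7-O-allylluteolin 6 (not isolated)
Conditions: N,N-diethylaniline, 200–210 °C (sealed vessel or microwave), Ar
Reagents that add atoms: none
Why: Two aromatic Claisen rearrangements ([3,3] shift from oxygen to the ortho carbon, then enolisation back to the phenol), one on each ring and in either order. On ring B the only open carbon ortho to O4' is C5'; on ring A the shift should go mainly to C8, the site taken in 7-allyloxyflavones, with migration to C6 as the competing path because the chelated 5-OH works in that direction. Any ring-A regioisomer is removed by chromatography or crystallisation before going on.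

Step 3
Reactants: 7 8,5'-diallylluteolin; 8 chloromethyl methyl ether
Product: 9 8,5'-diallyl-7,3',4'-tri-O-MOM-luteolin [8-allyl-2-[3-allyl-4,5-bis(methoxymethoxy)phenyl]-5-hydroxy-7-(methoxymethoxy)chromen-4-one]
Conditions: MOMCl (3.6 equiv), i-Pr2NEt (5 equiv), CH2Cl2, 0 °C → rt
Reagents that add atoms: chloromethyl methyl ether, COCCl
Why: O-alkylation of the three free phenols with an α-chloro ether and a hindered amine base. The 5-OH is held by its hydrogen bond to C4=O and is not alkylated under amine conditions; the acetals mask the catechol and make the flavone soluble in CH2Cl2.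

Step 4
Reactants: 9 8,5'-diallyl-7,3',4'-tri-O-MOM-luteolin; 10 2-methyl-2-butene
Product: 13 7,3',4'-tri-O-MOM epimedokoreanin B [5-hydroxy-7-(methoxymethoxy)-2-[4,5-bis(methoxymethoxy)-3-(3-methylbut-2-enyl)phenyl]-8-(3-methylbut-2-enyl)chromen-4-one], via 8-prenyl-5'-allyl tri-O-MOM flavone 11 (not isolated), via 8-allyl-5'-prenyl tri-O-MOM flavone 12 (not isolated)
Conditions: RuCl2(=CHPh)(PCy3)(H2IMes) (second-generation Grubbs catalyst, 10 mol% in two portions), 2-methyl-2-butene/CH2Cl2 (1:1), 1,4-benzoquinone (10 mol%), 40 °C, sealed tube
Reagents that add atoms: 2-methyl-2-butene, CC=C(C)C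
Why: Olefin cross-metathesis by the metallacyclobutane mechanism: after loss of PCy3 the Ru=CHR carbene exchanges with a terminal CH=CH2 of 9 and passes through [2+2]/retro-[2+2] cycles with 10, so that each Ar–CH2–CH= unit ends up joined to the isopropylidene carbon while propene leaves. The closest known reaction type is the conversion of allylarenes, allylated flavonoids among them, into prenylarenes with 10 and this catalyst. No ring is closed and no stereocentre is formed, and because each new alkene carries two methyl groups on one carbon there is no E/Z question. Cross- over self-metathesis is secured by using 10 as co-solvent in large excess. Transfer of the ethylidene end of 10 is self-correcting, since the resulting disubstituted alkene stays reactive and is carried on, whereas the trisubstituted prenyl alkene is too hindered to re-enter the cycle. Migration of the double bond into conjugation with the arene is held back by the low temperature and by benzoquinone, which intercepts Ru–H species from catalyst decay. In the substrate, the C2=C3 bond of ring C is trisubstituted and push–pull polarised and should not take part, the 5-OH is tied up in the chelate, and the MOM ethers keep the catechol from binding the Ru centre.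

Step 5
Reactants: 13 7,3',4'-tri-O-MOM epimedokoreanin B
Product: 14 epimedokoreanin B [5,7-dihydroxy-2-[3,4-dihydroxy-5-(3-methylbut-2-enyl)phenyl]-8-(3-methylbut-2-enyl)chromen-4-one]
Conditions: HCl (ca. 1 M) in MeOH/H2O (9:1), rt → 40 °C, Ar; then aq. NaHCO3 at full conversion
Reagents that add atoms: none
Why: Acid-catalysed acetal cleavage (transacetalisation to methanol) of the three aryl MOM ethers. Aryl MOM acetals ionise through an oxocarbenium ion much more easily than a trisubstituted alkene is protonated, so dilute acid at low temperature for a limited time should free the phenols without closing chromans.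

## Compound list

1 | luteolin, 2-(3,4-dihydroxyphenyl)-5,7-dihydroxychromen-4-one | O=c1cc(-c2ccc(O)c(O)c2)oc2cc(O)cc(O)c12 | starting material
2 | allyl bromide (3-bromoprop-1-ene) | C=CCBr | starting material
3 | 7-O-allylluteolin, 7-allyloxy-2-(3,4-dihydroxyphenyl)-5-hydroxychromen-4-one | C=CCOc1cc(O)c2c(c1)oc(-c1ccc(O)c(O)c1)cc2=O | intermediate
4 | 7,4'-di-O-allylluteolin, 7-allyloxy-2-(4-allyloxy-3-hydroxyphenyl)-5-hydroxychromen-4-one | C=CCOc1cc(O)c2c(c1)oc(-c1ccc(OCC=C)c(O)c1)cc2=O | intermediate
5 | 8-allyl-4'-O-allylluteolin, 8-allyl-2-(4-allyloxy-3-hydroxyphenyl)-5,7-dihydroxychromen-4-one | C=CCOc1ccc(-c2cc(=O)c3c(O)cc(O)c(CC=C)c3o2)cc1O | intermediate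
6 | 5'-allyl-7-O-allylluteolin, 7-allyloxy-2-(3-allyl-4,5-dihydroxyphenyl)-5-hydroxychromen-4-one | C=CCOc1cc(O)c2c(c1)oc(-c1cc(O)c(O)c(CC=C)c1)cc2=O | intermediate
7 | 8,5'-diallylluteolin, 8-allyl-2-(3-allyl-4,5-dihydroxyphenyl)-5,7-dihydroxychromen-4-one | C=CCc1cc(-c2cc(=O)c3c(O)cc(O)c(CC=C)c3o2)cc(O)c1O | intermediate
8 | chloromethyl methyl ether (MOMCl) | COCCl | starting material
9 | 8,5'-diallyl-7,3',4'-tri-O-MOM-luteolin, 8-allyl-2-[3-allyl-4,5-bis(methoxymethoxy)phenyl]-5-hydroxy-7-(methoxymethoxy)chromen-4-one | C=CCc1cc(-c2cc(=O)c3c(O)cc(OCOC)c(CC=C)c3o2)cc(OCOC)c1OCOC | intermediate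
10 | 2-methyl-2-butene | CC=C(C)C | starting material
11 | 8-prenyl-5'-allyl tri-O-MOM flavone, 2-[3-allyl-4,5-bis(methoxymethoxy)phenyl]-5-hydroxy-7-(methoxymethoxy)-8-(3-methylbut-2-enyl)chromen-4-one | C=CCc1cc(-c2cc(=O)c3c(O)cc(OCOC)c(CC=C(C)C)c3o2)cc(OCOC)c1OCOC | intermediate
12 | 8-allyl-5'-prenyl tri-O-MOM flavone, 8-allyl-2-[4,5-bis(methoxymethoxy)-3-(3-methylbut-2-enyl)phenyl]-5-hydroxy-7-(methoxymethoxy)chromen-4-one | CC(C)=CCc1cc(-c2cc(=O)c3c(O)cc(OCOC)c(CC=C)c3o2)cc(OCOC)c1OCOC | intermediate
13 | 7,3',4'-tri-O-MOM epimedokoreanin B | CC(C)=CCc1cc(-c2cc(=O)c3c(O)cc(OCOC)c(CC=C(C)C)c3o2)cc(OCOC)c1OCOC | intermediate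
14 | epimedokoreanin B | CC(C)=CCc1cc(-c2cc(=O)c3c(O)cc(O)c(CC=C(C)C)c3o2)cc(O)c1O | target

## Step count and least certain steps

Total step count: 5. Longest linear sequence: 5 steps (1 → 4 → 7 → 9 → 13 → 14).

**Step 4 (key step).**
- What may go wrong: the catalyst may die before both termini have reacted; the double bond may migrate into conjugation with the arene; the ethylidene end of 10 may be delivered without onward conversion, leaving a one-carbon-short chain.
- Fallback, from 9 back to 13: both terminal alkenes of 9 would be cleaved by the Lemieux–Johnson procedure (OsO4 cat., NaIO4, 2,6-lutidine, dioxane/H2O) to the bis(arylacetaldehyde) F1. F1 would be treated at once in a Wittig reaction with the ylide from isopropyltriphenylphosphonium iodide and KN(SiMe3)2 (excess, since the 5-OH consumes one equivalent) in THF at −78 °C → 0 °C, giving 13.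

**Step 2.**
- What may go wrong: the ring-A allyl group may migrate to C6 instead of C8 to a larger extent than expected, because the O5–H···O4 chelate favours that direction; on long heating the new ortho-allyl phenols may add across their own alkenes.
- Fallback, from 4 back to 7: the chelate is removed before the rearrangement. 4 would be capped at O5 and O3' with 8 (NaH, DMF, 0 °C) to give 5,3'-bis-O-MOM-7,4'-di-O-allylluteolin F2. Without the chelate, ring A should behave as a plain 7-allyloxyflavone, and heating in N,N-diethylaniline should give 8,5'-diallyl-5,3'-bis-O-MOM-luteolin F3. Methanolic HCl, to which allyl groups are inert, then returns 7.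

**Step 1.**
- What may go wrong: alkylation at O3' in place of, or in addition to, O4', and over-alkylation, if the acidity difference within the catechol proves too small in practice.
- Fallback, from 2 back to 7: the 3'-oxygen is marked by a methyl ether instead of relying on kinetics. Chrysoeriol F4 (purchased; luteolin 3'-methyl ether), which has only 7-OH and 4'-OH open besides the chelated 5-OH, would be allylated with 2 (K2CO3, DMF) to 7,4'-di-O-allylchrysoeriol F5. The same thermal Claisen rearrangement would give 8,5'-diallylchrysoeriol F6. Cleavage of the aryl methyl ether with BBr3 (CH2Cl2, −78 °C → 0 °C), conditions that allyl-substituted guaiacols tolerate, would give 7.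

**Step 5.**
- What may go wrong: acid-promoted addition of the neighbouring phenol, or of methanol or water, across a prenyl alkene may compete with acetal cleavage, most readily at the electron-rich ring A.
- Fallback, from 7 to 14: acid is avoided altogether. 7 would be peracetylated (Ac2O, pyridine, DMAP) to the tetraacetate F7. F7 would undergo the same cross-metathesis with 10 and RuCl2(=CHPh)(PCy3)(H2IMes) to give tetra-O-acetyl epimedokoreanin B F8. Methanolysis (K2CO3, degassed MeOH, 0 °C, then acidification to pH 5–6) would give 14.

## Further compounds

F1 | step 4 | 5-hydroxy-7-(methoxymethoxy)-8-(2-oxoethyl)-2-[4,5-bis(methoxymethoxy)-3-(2-oxoethyl)phenyl]chromen-4-one | O=CCc1cc(-c2cc(=O)c3c(O)cc(OCOC)c(CC=O)c3o2)cc(OCOC)c1OCOC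
F2 | step 2 | 5,3'-bis-O-MOM-7,4'-di-O-allylluteolin | C=CCOc1cc(OCOC)c2c(c1)oc(-c1ccc(OCC=C)c(OCOC)c1)cc2=O
F3 | step 2 | 8,5'-diallyl-5,3'-bis-O-MOM-luteolin | C=CCc1cc(-c2cc(=O)c3c(OCOC)cc(O)c(CC=C)c3o2)cc(OCOC)c1O
F4 | step 1 | chrysoeriol (purchased), 5,7-dihydroxy-2-(4-hydroxy-3-methoxyphenyl)chromen-4-one | COc1cc(-c2cc(=O)c3c(O)cc(O)cc3o2)ccc1O
F5 | step 1 | 7,4'-di-O-allylchrysoeriol | C=CCOc1cc(O)c2c(c1)oc(-c1ccc(OCC=C)c(OC)c1)cc2=O
F6 | step 1 | 8,5'-diallylchrysoeriol | C=CCc1cc(-c2cc(=O)c3c(O)cc(O)c(CC=C)c3o2)cc(OC)c1O
F7 | step 5 | 8,5'-diallylluteolin 5,7,3',4'-tetraacetate | C=CCc1cc(-c2cc(=O)c3c(OC(C)=O)cc(OC(C)=O)c(CC=C)c3o2)cc(OC(C)=O)c1OC(C)=O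
F8 | step 5 | 5,7,3',4'-tetra-O-acetyl epimedokoreanin B | CC(C)=CCc1cc(-c2cc(=O)c3c(OC(C)=O)cc(OC(C)=O)c(CC=C(C)C)c3o2)cc(OC(C)=O)c1OC(C)=O
A1 | alternative 1 | 3',4'-di-O-allyl-5-O-methyl epimedokoreanin B | CC(C)=CCc1cc(-c2cc(=O)c3c(OC)cc(O)c(CC=C(C)C)c3o2)cc(OCC=C)c1OCC=C
A2 | alternative 1 | (Z)-3-[3,4-bis(allyloxy)-5-(3-methylbut-2-enyl)phenyl]-3-[3-hydroxy-5-methoxy-2-(3-methylbut-2-enyl)phenoxy]acrylic acid | OC(=O)/C=C(\Oc1cc(OC)cc(O)c1CC=C(C)C)c1cc(CC=C(C)C)c(OCC=C)c(OCC=C)c1
A3 | alternative 2 | 3',4'-di-O-MOM epimedokoreanin B | CC(C)=CCc1cc(-c2cc(=O)c3c(O)cc(O)c(CC=C(C)C)c3o2)cc(OCOC)c1OCOC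
A4 | alternative 2 | methyl 4-{6-[4,5-bis(methoxymethoxy)-3-(3-methylbut-2-enyl)phenyl]-4-oxo-4H-pyran-2-yl}-7-methyl-3-oxooct-6-enoate (racemic) | COC(=O)CC(=O)C(CC=C(C)C)c1cc(=O)cc(-c2cc(CC=C(C)C)c(OCOC)c(OCOC)c2)o1
A5 | alternative 3 | 7,3'-di-O-MOM epimedokoreanin B | CC(C)=CCc1cc(-c2cc(=O)c3c(O)cc(OCOC)c(CC=C(C)C)c3o2)cc(OCOC)c1O
A6 | alternative 3 | 5-O-prenyl-4'-O-(1,1-dimethylallyl)-7,3'-di-O-MOM-luteolin | C=CC(C)(C)Oc1ccc(-c2cc(=O)c3c(OCC=C(C)C)cc(OCOC)cc3o2)cc1OCOC
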